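Pdt climbs fast in these flasks and then nearly stops, and two of us dispute what stops it. Each turn of the overall reaction makes one Pdt from one Sbt and one Ptn. Friday's run charges less Sbt than Ptn, so by the overall reaction Sbt is its limiting reagent, and I count turns as shares of the Sbt charged.

| setting | Friday's | Sunday's | Wednesday's | Monday's |
|---|---|---|---|---|
| Sbt | 250 mM | 250 mM | 750 mM | 250 mM |
| Ptn | 275 mM | 550 mM | 275 mM | 275 mM |
| Pdt |  |  |  | 75.0 mM |
| time |  |  |  | 6.2 h |

| run | time / h | [Pdt] / mM |
|---|---|---|
| Friday's run | 0.25 | 58.2 |
| Friday's run | 0.55 | 86.9 |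
| Friday's run | 1.2 | 106.1 |
| Friday's run | 2.8 | 119.6 |
| Friday's run | 6.2 | 125.6 |
| Sunday's run | 0.25 | 86.9 |
| Sunday's run | 0.55 | 123.1 |
| Sunday's run | 1.2 | 148.3 |
| Sunday's run | 2.8 | 161.1 |
| Sunday's run | 6.2 | 167.0 |
| Wednesday's run | 0.25 | 103.3 |
| Wednesday's run | 0.55 | 142.4 |
| Wednesday's run | 1.2 | 167.5 |
| Wednesday's run | 2.8 | 181.2 |
| Wednesday's run | 6.2 | 184.9 |

(readings scatter by 0.8 mM)

* the exponent of [Ptn] in the starting rate at the charge of the Friday's run (at the point where two percent of the Sbt have become Pdt)
* the exponent of [Sbt] in the starting rate at the charge of the Friday's run (at the point where two percent of the Sbt have become Pdt) (one fixed amount of Pdt, the same in the runs compared)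
* Pdt in the Monday's run at 6.2 h, as a share of the Sbt charged

- Overall: Sbt + Ptn -> Pdt.
- Constant volume, constant temperature.
- "The second partner" is Ptn.
- An order is taken over about fifteen percent of the charge, up and down.
- A share of Pdt counts the Pdt that was charged too.

The quantity I carry is the made share: Pdt made by 6.2 h, with any charged Pdt left out, per Sbt charged. In Friday's run the last reading gives it as 50.2 %.

My colleague holds the brake view: Pdt, as it builds, holds back its own formation. In Friday's run the made share grows at 0.931 h⁻¹ over the opening interval and at 0.00706 h⁻¹ over the last, and my colleague reads that collapse against the rising Pdt.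

I hold the drain view: Sbt and Ptn also leave by routes that make no Pdt, and Pdt is a bystander. My number is a balance ratio, Pdt over the product of what one-for-one turning leaves of each partner. On last readings it is 6.76 M⁻¹ in Friday's run and 3.63 M⁻¹ in Wednesday's, so these two last readings do not fit one balance ratio.

I grant the brake this much: in Friday's run Pdt and elapsed time rise together, so that curve describes a brake as well as a drain.

Monday's run pulls them apart, since it has Friday's charge plus Pdt at 30.0 % of the Sbt. If Pdt is a bystander, Monday's run makes Friday's turns, and I reckon 80.2 %.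

The forecast, from the brake side, gives 0.95 for Ptn, 0.85 for Sbt and 62 % for Monday's run, on the ground that “Pdt is holding back the reaction through inhibition or reversal”.

The flask gives 79.8 % for Monday's run, with orders 0.80 for Ptn and 0.83 for Sbt.

    Sbt + Ptn ⇌ Imd, settled at all times (2.040 M⁻¹)
    Sbt + Ptn → Pdt (10.48 M⁻¹ h⁻¹)
    2 Ptn → L (4.428 M⁻¹ h⁻¹)
    2 Sbt → E (6.552 M⁻¹ h⁻¹)

The step joining Sbt with Sbt to E moves the readings by 58 in units of the scatter, root mean square. Without the charged Pdt, Monday's made share is 49.8 %, against 50.2 % from Friday's last reading, a gap of 0.40 percentage points where one reading scatters by 0.320 % of the Sbt charged. Wednesday's last reading has a made share of 24.7 % at 6.2 h, and the Pdt made comes to a quarter of its Sbt later than that, at 8.90 h.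

The earlier runs and the new flask were computed with constants of no real substance, noise included.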